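The flavonol is cut at C3–C4 of ring C, the bond between the C4 carbonyl carbon and the oxygen-bearing C3, which is an acyloin linkage at a higher oxidation level. Both carbons are then aldehydes, already joined through the O1–C2 aryl ether that ties ring A to the carbon carrying ring B. One carbene-catalysed intramolecular benzoin reaction forms C3–C4, closes ring C and gives the 3-hydroxychroman-4-one; dehydrogenation and MOM removal finish the synthesis. The precursor is a tris-MOM dialdehyde in which the ring A formyl group, the required acyl-anion donor, and an α-aryl-α-aryloxy acetaldehyde, the acceptor, stand in a 1,6-relationship.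

Key step: step 15

Remark on the chemistry: flavonol locants (O1, C2–C8a) are used for ring A and ring C; in ring B, C1′ is bonded to C2, C2′ carries the prenyl group, C3′ and C4′ carry the fused dimethylpyran (oxygen on C4′) and C5′ the hydroxyl group; the target has no stereocentre, so the benzylic centre of 15–25 is racemic and is erased in step 16.

Step 1
Reactants: 1 2,4,6-trihydroxybenzaldehyde; 2 3-methylbut-2-en-1-ol
Product: 3 2,6-dihydroxy-4-[(3-methylbut-2-en-1-yl)oxy]benzaldehyde
Conditions: PPh3, DIAD, THF, 0 °C to rt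
Reagents that add atoms: none
Why: Mitsunobu etherification, in which the 4-OH, the most acidic hydroxyl and the only one not hydrogen-bonded to the formyl group, is alkylated by the activated primary allylic alcohol without the C-alkylation that a free phloroglucinol phenoxide can undergo.

Step 2
Reactants: 3 2,6-dihydroxy-4-(prenyloxy)benzaldehyde
Product: 5 2,4,6-trihydroxy-3-(2-methylbut-3-en-2-yl)benzaldehyde, via ortho-dienone 4 (not isolated)
Conditions: PhNEt2, 170 °C, argon
Reagents that add atoms: none
Why: Aromatic Claisen rearrangement, in which the [3,3] shift delivers the dimethyl-substituted allyl terminus to either of the two equivalent ortho carbons and ortho-dienone 4 tautomerises to the phenol, while onward Cope migration to the para carbon is closed off because that carbon carries the formyl group.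

Step 3
Reactants: 5 2,4,6-trihydroxy-3-(2-methylbut-3-en-2-yl)benzaldehyde
Product: 6 2-hydroxy-4,6-bis(methoxymethoxy)-3-(2-methylbut-3-en-2-yl)benzaldehyde
Conditions: MOMCl (2.2 equiv), i-Pr2NEt, CH2Cl2, 0 °C to rt
Reagents that add atoms: chloromethyl methyl ether, COCCl
Why: Williamson-type acetal formation, in which the unchelated 4-OH and the less hindered chelated 6-OH react, while the 2-OH, flanked by the tertiary alkyl group and hydrogen-bonded to the formyl group, should stay free.

Step 4
Reactants: 7 3-(benzyloxy)-4-hydroxybenzaldehyde; 8 3-chloro-3-methylbut-1-yne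
Product: 10 8-(benzyloxy)-2,2-dimethyl-2H-chromene-6-carbaldehyde, via aryl propargyl ether 9 (not isolated)
Conditions: K2CO3, KI, CuI (cat.), DMF, 65 °C; then 150 °C
Reagents that add atoms: none
Why: Copper-assisted O-alkylation with the tertiary propargylic chloride is followed on heating by propargyl Claisen rearrangement to the free ortho carbon, 1,5-hydrogen shift and 6π-electrocyclisation, the standard route to 2,2-dimethyl-2H-chromenes.

Step 5
Reactants: 10 8-(benzyloxy)-2,2-dimethyl-2H-chromene-6-carbaldehyde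
Product: 11 8-hydroxy-2,2-dimethylchromane-6-carbaldehyde
Conditions: H2 (1 atm), 10% Pd/C, EtOAc, rt
Reagents that add atoms: none
Why: Catalytic hydrogenation saturates the styrene-type C3=C4 bond of the chromene and hydrogenolyses the benzyl ether in one operation, both being faster than reduction of the aryl aldehyde under these mild conditions.

Step 6
Reactants: 11 8-hydroxy-2,2-dimethylchromane-6-carbaldehyde
Product: 12 8-(methoxymethoxy)-2,2-dimethylchromane-6-carbaldehyde
Conditions: MOMCl, i-Pr2NEt, CH2Cl2, 0 °C to rt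
Reagents that add atoms: chloromethyl methyl ether, COCCl
Why: Williamson-type protection of the only free phenol as a MOM ether, the group that is removed together with the two on ring A at the end.

Step 7
Reactants: 12 8-(methoxymethoxy)-2,2-dimethylchromane-6-carbaldehyde
Product: 13 5-bromo-8-(methoxymethoxy)-2,2-dimethylchromane-6-carbaldehyde
Conditions: NBS, DMF, 0 °C to rt, dark
Reagents that add atoms: N-bromosuccinimide, O=C1CCC(=O)N1Br
Why: Electrophilic aromatic bromination, in which the MOM-ether oxygen (unlike the ring oxygen, not conjugated with the formyl group) directs to its para position C5, which is also ortho to the C4a alkyl carbon, as in the bromination of 3,4-dialkoxybenzaldehydes at C6.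

Step 8
Reactants: 13 5-bromo-8-(methoxymethoxy)-2,2-dimethylchromane-6-carbaldehyde; 14 bromoform
Product: 16 2-[5-bromo-8-(methoxymethoxy)-2,2-dimethylchroman-6-yl]-2-hydroxyacetic acid (racemic), via tribromomethyl carbinol 15 (not isolated)
Conditions: KOH, LiCl, 1,4-dioxane/H2O, 0–5 °C; acidified to pH 3 on work-up
Reagents that add atoms: potassium hydroxide, [K+].[OH-]
Why: Haloform-type homologation (Jocic–Reeve reaction), in which tribromomethanide adds to the aldehyde and hydroxide converts carbinol 15 into the α-hydroxy acid, so that the aldehyde carbon becomes the future C2 and the bromoform carbon the future C3; MOM ethers and the aryl bromide tolerate aqueous KOH, and no alkene that dibromocarbene could attack is present yet.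

Step 9
Reactants: 16 2-[5-bromo-8-(methoxymethoxy)-2,2-dimethylchroman-6-yl]-2-hydroxyacetic acid
Product: 17 methyl 2-[5-bromo-8-(methoxymethoxy)-2,2-dimethylchroman-6-yl]-2-hydroxyacetate (racemic)
Conditions: MeI, KHCO3, DMF, rt
Reagents that add atoms: iodomethane, CI
Why: SN2 O-alkylation of the carboxylate under a base too weak to deprotonate the secondary alcohol.

Step 10
Reactants: 17 methyl 2-[5-bromo-8-(methoxymethoxy)-2,2-dimethylchroman-6-yl]-2-hydroxyacetate; 18 tributyl(3-methylbut-2-en-1-yl)stannane
Product: 19 methyl 2-hydroxy-2-[8-(methoxymethoxy)-2,2-dimethyl-5-(3-methylbut-2-en-1-yl)chroman-6-yl]acetate (racemic)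
Conditions: Pd2(dba)3 (cat.), P(t-Bu)3 (cat.), CsF, 1,4-dioxane, 90 °C
Reagents that add atoms: none
Why: Stille coupling, in which zerovalent palladium inserts into the C–Br bond, the prenyl group is transferred from tin, and reductive elimination at the unsubstituted CH2 terminus is favoured by the two ortho substituents of the aryl group, so the linear prenyl arene should result.

Step 11
Reactants: 19 methyl 2-hydroxy-2-[8-(methoxymethoxy)-2,2-dimethyl-5-(3-methylbut-2-en-1-yl)chroman-6-yl]acetate
Product: 20 methyl 2-[8-(methoxymethoxy)-2,2-dimethyl-5-(3-methylbut-2-en-1-yl)chroman-6-yl]-2-[(methylsulfonyl)oxy]acetate (racemic)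
Conditions: MsCl, Et3N, CH2Cl2, −20 °C; used crude
Reagents that add atoms: methanesulfonyl chloride, CS(=O)(=O)Cl
Why: Sulfonylation turns the secondary alcohol into a leaving group, and the adjacent ester disfavours ionisation, so the benzylic mesylate should last long enough to be used crude.

Step 12
Reactants: 6 2-hydroxy-4,6-bis(methoxymethoxy)-3-(2-methylbut-3-en-2-yl)benzaldehyde; 20 mesylate of the ring B hydroxy ester
Product: 21 methyl 2-[2-formyl-3,5-bis(methoxymethoxy)-6-(2-methylbut-3-en-2-yl)phenoxy]-2-[8-(methoxymethoxy)-2,2-dimethyl-5-(3-methylbut-2-en-1-yl)chroman-6-yl]acetate (racemic)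
Conditions: Cs2CO3, MeCN, 40 °C
Reagents that add atoms: none
Why: Williamson ether synthesis (SN2) at a benzylic, α-carbonyl carbon that has no β-hydrogen, so elimination cannot compete; the O1–C2 bond forms and C2 is racemic.

Step 13
Reactants: 21 ether ester
Product: 22 2-[2-(hydroxymethyl)-3,5-bis(methoxymethoxy)-6-(2-methylbut-3-en-2-yl)phenoxy]-2-[8-(methoxymethoxy)-2,2-dimethyl-5-(3-methylbut-2-en-1-yl)chroman-6-yl]ethanol (racemic)
Conditions: LiAlH4, THF, 0 °C
Reagents that add atoms: none
Why: Hydride reduction of the ester and the aldehyde to the two primary alcohols; MOM acetals, aryl ethers and isolated alkenes are inert to LiAlH4.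

Step 14
Reactants: 22 diol
Product: 23 2-{1-[8-(methoxymethoxy)-2,2-dimethyl-5-(3-methylbut-2-en-1-yl)chroman-6-yl]-2-oxoethoxy}-4,6-bis(methoxymethoxy)-3-(2-methylbut-3-en-2-yl)benzaldehyde (racemic)
Conditions: Dess–Martin periodinane, pyridine, CH2Cl2, 0 °C to rt; used at once
Reagents that add atoms: none
Why: Dess–Martin oxidation of both primary alcohols to aldehydes under buffered, non-basic conditions that spare the MOM groups and alkenes and do not enolise the sensitive α-aryloxy aldehyde.

Step 15
Reactants: 23 dialdehyde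
Product: 24 (2R*,3R*)-3-hydroxy-5,7-bis(methoxymethoxy)-2-[8-(methoxymethoxy)-2,2-dimethyl-5-(3-methylbut-2-en-1-yl)chroman-6-yl]-8-(2-methylbut-3-en-2-yl)chroman-4-one (trans; racemic)
Conditions: 2-(pentafluorophenyl)-6,7-dihydro-5H-pyrrolo[2,1-c][1,2,4]triazol-2-ium tetrafluoroborate (20 mol %), Et3N (20 mol %), toluene (0.02 M), 25 °C, argon
Reagents that add atoms: none
Why: The triazolylidene set free by Et3N adds to the ring A formyl carbon (C4), proton transfer turns this carbon into an enaminol acyl-anion equivalent, and it attacks the aliphatic aldehyde carbon (C3), after which proton transfer and loss of the carbene leave the C4 ketone and the C3 carbinol. The closest known reaction type is the carbene-catalysed intramolecular crossed benzoin cyclisation of 2-(2-oxoalkoxy)benzaldehydes to 3-hydroxychroman-4-ones. Ring C closes in a 6-exo-trig mode across the tether C4a–C8a–O1–C2. The one new stereocentre, C3, should form trans to the C2 aryl group under substrate control: a chair-like transition state places the ring B aryl group equatorial, and C2 (α to the aldehyde before closure) and C3 (α to the ketone after it) can both equilibrate under the amine, so the diequatorial racemate results. The step needs the ring A aldehyde and not the aliphatic one to act as donor, because an acyl-anion equivalent on C3 could expel the ring A aryloxide from C2; the substrate favours this since the aliphatic formyl group hangs on a crowded tertiary carbon (2′-prenylaryl plus a 2,6-disubstituted aryloxy group) that slows its conversion into an enaminol, is the more electrophilic acceptor, and leads to the aryl ketone conjugated with the trioxygenated ring A, the more stable acyloin. Ring closure is favoured over intermolecular benzoin coupling by the six-membered transition state, helped by dilution.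

Step 16
Reactants: 24 trans-dihydroflavonol
Product: 26 3-hydroxy-5,7-bis(methoxymethoxy)-2-[8-(methoxymethoxy)-2,2-dimethyl-5-(3-methylbut-2-en-1-yl)chroman-6-yl]-8-(2-methylbut-3-en-2-yl)-4H-chromen-4-one, via chromane-3,4-dione 25 (not isolated)
Conditions: Dess–Martin periodinane, pyridine, CH2Cl2, rt
Reagents that add atoms: none
Why: Dess–Martin oxidation of the secondary α-ketol gives chromane-3,4-dione 25, whose C2–H enolises at once towards C3 to form the aromatic 3-hydroxy-4-pyranone, so both stereocentres disappear.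

Step 17
Reactants: 26 tris-MOM flavonol
Product: 27 Broussoflavonol E
Conditions: HCl (2 M), MeOH/H2O 9:1, 45 °C
Reagents that add atoms: none
Why: Acid-catalysed acetal exchange with methanol removes the three MOM groups, and dilute acid at moderate temperature is chosen because acetal cleavage should be faster than protonation of the prenyl and 1,1-dimethylallyl double bonds.

Compound list

1 | 2,4,6-trihydroxybenzaldehyde | O=Cc1c(O)cc(O)cc1O | starting material
2 | 3-methylbut-2-en-1-ol | CC(C)=CCO | starting material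
3 | 2,6-dihydroxy-4-[(3-methylbut-2-en-1-yl)oxy]benzaldehyde | O=Cc1c(O)cc(OCC=C(C)C)cc1O | intermediate
4 | 2-formyl-3,5-dihydroxy-6-(2-methylbut-3-en-2-yl)cyclohexa-2,4-dienone (ortho-dienone, racemic) | O=CC1=C(O)C(C(C)(C)C=C)C(=O)C=C1O | intermediate (not isolated)
5 | 2,4,6-trihydroxy-3-(2-methylbut-3-en-2-yl)benzaldehyde | O=Cc1c(O)cc(O)c(C(C)(C)C=C)c1O | intermediate
6 | 2-hydroxy-4,6-bis(methoxymethoxy)-3-(2-methylbut-3-en-2-yl)benzaldehyde | O=Cc1c(O)c(C(C)(C)C=C)c(OCOC)cc1OCOC | intermediate
7 | 3-(benzyloxy)-4-hydroxybenzaldehyde | O=Cc1ccc(O)c(OCc2ccccc2)c1 | starting material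
8 | 3-chloro-3-methylbut-1-yne | CC(C)(Cl)C#C | starting material
9 | 3-(benzyloxy)-4-[(2-methylbut-3-yn-2-yl)oxy]benzaldehyde | O=Cc1ccc(OC(C)(C)C#C)c(OCc2ccccc2)c1 | intermediate (not isolated)
10 | 8-(benzyloxy)-2,2-dimethyl-2H-chromene-6-carbaldehyde | O=Cc1cc2C=CC(C)(C)Oc2c(OCc3ccccc3)c1 | intermediate
11 | 8-hydroxy-2,2-dimethylchromane-6-carbaldehyde | O=Cc1cc2CCC(C)(C)Oc2c(O)c1 | intermediate
12 | 8-(methoxymethoxy)-2,2-dimethylchromane-6-carbaldehyde | O=Cc1cc2CCC(C)(C)Oc2c(OCOC)c1 | intermediate
13 | 5-bromo-8-(methoxymethoxy)-2,2-dimethylchromane-6-carbaldehyde | O=Cc1cc(OCOC)c2OC(C)(C)CCc2c1Br | intermediate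
14 | bromoform | BrC(Br)Br | starting material
15 | 2,2,2-tribromo-1-[5-bromo-8-(methoxymethoxy)-2,2-dimethylchroman-6-yl]ethanol (racemic) | OC(c1cc(OCOC)c2OC(C)(C)CCc2c1Br)C(Br)(Br)Br | intermediate (not isolated)
16 | 2-[5-bromo-8-(methoxymethoxy)-2,2-dimethylchroman-6-yl]-2-hydroxyacetic acid (racemic) | OC(=O)C(O)c1cc(OCOC)c2OC(C)(C)CCc2c1Br | intermediate
17 | methyl 2-[5-bromo-8-(methoxymethoxy)-2,2-dimethylchroman-6-yl]-2-hydroxyacetate (racemic) | COC(=O)C(O)c1cc(OCOC)c2OC(C)(C)CCc2c1Br | intermediate
18 | tributyl(3-methylbut-2-en-1-yl)stannane | CCCC[Sn](CCCC)(CCCC)CC=C(C)C | starting material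
19 | methyl 2-hydroxy-2-[8-(methoxymethoxy)-2,2-dimethyl-5-(3-methylbut-2-en-1-yl)chroman-6-yl]acetate (racemic) | COC(=O)C(O)c1cc(OCOC)c2OC(C)(C)CCc2c1CC=C(C)C | intermediate
20 | methyl 2-[8-(methoxymethoxy)-2,2-dimethyl-5-(3-methylbut-2-en-1-yl)chroman-6-yl]-2-[(methylsulfonyl)oxy]acetate (racemic) | COC(=O)C(OS(C)(=O)=O)c1cc(OCOC)c2OC(C)(C)CCc2c1CC=C(C)C | intermediate
21 | methyl 2-[2-formyl-3,5-bis(methoxymethoxy)-6-(2-methylbut-3-en-2-yl)phenoxy]-2-[8-(methoxymethoxy)-2,2-dimethyl-5-(3-methylbut-2-en-1-yl)chroman-6-yl]acetate (racemic) | COC(=O)C(Oc1c(C=O)c(OCOC)cc(OCOC)c1C(C)(C)C=C)c1cc(OCOC)c2OC(C)(C)CCc2c1CC=C(C)C | intermediate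
22 | 2-[2-(hydroxymethyl)-3,5-bis(methoxymethoxy)-6-(2-methylbut-3-en-2-yl)phenoxy]-2-[8-(methoxymethoxy)-2,2-dimethyl-5-(3-methylbut-2-en-1-yl)chroman-6-yl]ethanol (racemic) | OCC(Oc1c(CO)c(OCOC)cc(OCOC)c1C(C)(C)C=C)c1cc(OCOC)c2OC(C)(C)CCc2c1CC=C(C)C | intermediate
23 | 2-{1-[8-(methoxymethoxy)-2,2-dimethyl-5-(3-methylbut-2-en-1-yl)chroman-6-yl]-2-oxoethoxy}-4,6-bis(methoxymethoxy)-3-(2-methylbut-3-en-2-yl)benzaldehyde (racemic; key-step precursor) | O=Cc1c(OCOC)cc(OCOC)c(C(C)(C)C=C)c1OC(C=O)c1cc(OCOC)c2OC(C)(C)CCc2c1CC=C(C)C | intermediate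
24 | (2R*,3R*)-3-hydroxy-5,7-bis(methoxymethoxy)-2-[8-(methoxymethoxy)-2,2-dimethyl-5-(3-methylbut-2-en-1-yl)chroman-6-yl]-8-(2-methylbut-3-en-2-yl)chroman-4-one (trans, racemic; the 2R,3R enantiomer is drawn) | CC(C)=CCc1c2CCC(C)(C)Oc2c(OCOC)cc1[C@@H]1[C@H](C(=O)c2c(OCOC)cc(OCOC)c(C(C)(C)C=C)c2O1)O | intermediate
25 | 5,7-bis(methoxymethoxy)-2-[8-(methoxymethoxy)-2,2-dimethyl-5-(3-methylbut-2-en-1-yl)chroman-6-yl]-8-(2-methylbut-3-en-2-yl)chromane-3,4-dione (racemic) | CC(C)=CCc1c2CCC(C)(C)Oc2c(OCOC)cc1C1Oc2c(C(C)(C)C=C)c(OCOC)cc(OCOC)c2C(=O)C1=O | intermediate (not isolated)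
26 | 3-hydroxy-5,7-bis(methoxymethoxy)-2-[8-(methoxymethoxy)-2,2-dimethyl-5-(3-methylbut-2-en-1-yl)chroman-6-yl]-8-(2-methylbut-3-en-2-yl)-4H-chromen-4-one | CC(C)=CCc1c2CCC(C)(C)Oc2c(OCOC)cc1-c1oc2c(C(C)(C)C=C)c(OCOC)cc(OCOC)c2c(=O)c1O | intermediate
27 | Broussoflavonol E, 3,5,7-trihydroxy-2-[8-hydroxy-2,2-dimethyl-5-(3-methylbut-2-en-1-yl)chroman-6-yl]-8-(2-methylbut-3-en-2-yl)-4H-chromen-4-one | C=CC(C)(C)c1c(O)cc(O)c2c(=O)c(O)c(-c3cc(O)c4c(c3CC=C(C)C)CCC(C)(C)O4)oc12 | target

Total step count: 17. Longest linear sequence: 14 steps (steps 4–17, from 7); the ring A branch (steps 1–3) joins at step 12.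

Steps most likely to fail

Step 15. The carbene may add first to the more electrophilic aliphatic aldehyde, and the acyl-anion equivalent formed there may expel the ring A aryloxide from C2 (β-elimination with internal redox) instead of closing the ring; amine-induced aldol closure of C2 onto the ring A formyl group may also compete. The fallback closes ring C at O1–C2 by the Algar–Flynn–Oyamada reaction; it sets out from 6 and 13 and comes back at 26. Phenol 6 would be treated with MeMgBr (THF, 0 °C) to give 1-[2-hydroxy-4,6-bis(methoxymethoxy)-3-(2-methylbut-3-en-2-yl)phenyl]ethanol F1, which MnO2 (CH2Cl2) would oxidise to 1-[2-hydroxy-4,6-bis(methoxymethoxy)-3-(2-methylbut-3-en-2-yl)phenyl]ethanone F2. Bromo aldehyde 13 would be coupled with stannane 18 under the conditions of step 10 to give 8-(methoxymethoxy)-2,2-dimethyl-5-(3-methylbut-2-en-1-yl)chromane-6-carbaldehyde F3. Claisen–Schmidt condensation of F2 with F3 (KOH, EtOH, rt) would give (E)-1-[2-hydroxy-4,6-bis(methoxymethoxy)-3-(2-methylbut-3-en-2-yl)phenyl]-3-[8-(methoxymethoxy)-2,2-dimethyl-5-(3-methylbut-2-en-1-yl)chroman-6-yl]prop-2-en-1-one F4, and alkaline hydrogen peroxide (H2O2, NaOH, MeOH, 0 °C) would convert this chalcone into protected flavonol 26, after which step 17 follows.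

Step 12. Substitution may be too slow, because a chelated phenoxide flanked by a formyl group and a tertiary alkyl group has to attack a secondary carbon next to an ortho-substituted arene; decomposition of the mesylate or carbonate-induced aldol closure of the product onto the ring A aldehyde may then take over. The fallback makes the O1–C2 bond by carbene O–H insertion, which has an early and sterically undemanding transition state; it sets out from 17 and 6 and comes back at 21. Hydroxy ester 17 would be oxidised with Dess–Martin periodinane to methyl 2-[5-bromo-8-(methoxymethoxy)-2,2-dimethylchroman-6-yl]-2-oxoacetate F5, condensed with TsNHNH2 (MeOH, 60 °C) to methyl 2-[5-bromo-8-(methoxymethoxy)-2,2-dimethylchroman-6-yl]-2-(tosylhydrazono)acetate F6, and treated with DBU (CH2Cl2, rt) to give methyl 2-[5-bromo-8-(methoxymethoxy)-2,2-dimethylchroman-6-yl]-2-diazoacetate F7. Decomposition of F7 with Rh2(OAc)4 (cat., CH2Cl2, rt) in the presence of phenol 6 would insert the carbene into the O–H bond and give methyl 2-[5-bromo-8-(methoxymethoxy)-2,2-dimethylchroman-6-yl]-2-[2-formyl-3,5-bis(methoxymethoxy)-6-(2-methylbut-3-en-2-yl)phenoxy]acetate F8. The prenyl group would then be introduced with stannane 18 as in step 10 to give 21. The bromide is kept until after the insertion because an ortho-prenyl group would trap the carbene by cyclopropanation.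

Step 10. The prenyl group may be delivered through its tertiary terminus (allylic transposition to the 1,1-dimethylallyl isomer), or loss of the stannane may outrun oxidative addition at the doubly ortho-substituted bromide. The fallback builds the prenyl group in two stages; it sets out from 17 and comes back at 19. Stille coupling of 17 with allyltributylstannane (catalyst and CsF as in step 10) would give methyl 2-[5-allyl-8-(methoxymethoxy)-2,2-dimethylchroman-6-yl]-2-hydroxyacetate F9, which has no regiochemical ambiguity. Olefin cross-metathesis with an excess of 2-methylbut-2-ene (second-generation Grubbs catalyst RuCl2(=CHPh)(PCy3)(H2IMes), CH2Cl2, 40 °C) would then turn the allyl into the prenyl group and give 19.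

Further compounds

F1 | step 15 | 1-[2-hydroxy-4,6-bis(methoxymethoxy)-3-(2-methylbut-3-en-2-yl)phenyl]ethanol (racemic) | CC(O)c1c(O)c(C(C)(C)C=C)c(OCOC)cc1OCOC
F2 | step 15 | 1-[2-hydroxy-4,6-bis(methoxymethoxy)-3-(2-methylbut-3-en-2-yl)phenyl]ethanone | CC(=O)c1c(O)c(C(C)(C)C=C)c(OCOC)cc1OCOC
F3 | step 15 | 8-(methoxymethoxy)-2,2-dimethyl-5-(3-methylbut-2-en-1-yl)chromane-6-carbaldehyde | O=Cc1cc(OCOC)c2OC(C)(C)CCc2c1CC=C(C)C
F4 | step 15 | (E)-1-[2-hydroxy-4,6-bis(methoxymethoxy)-3-(2-methylbut-3-en-2-yl)phenyl]-3-[8-(methoxymethoxy)-2,2-dimethyl-5-(3-methylbut-2-en-1-yl)chroman-6-yl]prop-2-en-1-one | O=C(/C=C/c1cc(OCOC)c2OC(C)(C)CCc2c1CC=C(C)C)c1c(O)c(C(C)(C)C=C)c(OCOC)cc1OCOC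
F5 | step 12 | methyl 2-[5-bromo-8-(methoxymethoxy)-2,2-dimethylchroman-6-yl]-2-oxoacetate | COC(=O)C(=O)c1cc(OCOC)c2OC(C)(C)CCc2c1Br
F6 | step 12 | methyl 2-[5-bromo-8-(methoxymethoxy)-2,2-dimethylchroman-6-yl]-2-(tosylhydrazono)acetate | COC(=O)C(=NNS(=O)(=O)c1ccc(C)cc1)c1cc(OCOC)c2OC(C)(C)CCc2c1Br
F7 | step 12 | methyl 2-[5-bromo-8-(methoxymethoxy)-2,2-dimethylchroman-6-yl]-2-diazoacetate | COC(=O)C(=[N+]=[N-])c1cc(OCOC)c2OC(C)(C)CCc2c1Br
F8 | step 12 | methyl 2-[5-bromo-8-(methoxymethoxy)-2,2-dimethylchroman-6-yl]-2-[2-formyl-3,5-bis(methoxymethoxy)-6-(2-methylbut-3-en-2-yl)phenoxy]acetate (racemic) | COC(=O)C(Oc1c(C=O)c(OCOC)cc(OCOC)c1C(C)(C)C=C)c1cc(OCOC)c2OC(C)(C)CCc2c1Br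
F9 | step 10 | methyl 2-[5-allyl-8-(methoxymethoxy)-2,2-dimethylchroman-6-yl]-2-hydroxyacetate (racemic) | COC(=O)C(O)c1cc(OCOC)c2OC(C)(C)CCc2c1CC=C
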